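## Analysis of the target

The target 19 (C28H28O10) is a linear tridepside. Three benzene rings are joined head to tail by two aryl ester (depside) bonds and closed by a methyl ester; there is no stereocentre and no fused or bridged ring. Ring A is the terminal 2-hydroxy-4-methoxy-6-methylbenzoyl group. Ring B is the central 2-methoxy-6-methylbenzoyl unit, acylated on O4 by ring A, and ring C is the methyl 2-methoxy-6-methylbenzoate, acylated on O4 by ring B. All three rings share one skeleton: C1 bears a carboxyl carbon, C6 a methyl group, C2 and C4 an oxygen atom, C3 and C5 hydrogen. They differ only at oxygen. In rings B and C the ortho oxygen O2 is methylated and the para oxygen O4 is acylated, whereas in ring A O2 is a free, hydrogen-bonded hydroxyl and O4 is methylated. Each of the three carbonyl groups is flanked by two ortho substituents (C2–O and C6–CH3), so acyl transfer at these carbons is slow, while the finished aryl esters are cleaved by alkoxide, hydroxide and amines. The difficulty therefore lies in two hindered ester bonds and in telling six phenolic oxygens apart, in opposite senses on ring A and on rings B and C, which normally costs protecting groups. The feature that invites the chosen move is this: in every ring, C1 and C6 with the carboxyl carbon and the C6 methyl group are the four carbons of a but-2-ynoate, and C2–C5 with O2 and O4 are a 1,1,3-trioxygenated buta-1,3-diene. Each ring can thus be grown by a Diels–Alder reaction on an ester that already exists, and the choice of diene decides which oxygen carries the methyl group.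

## Retrosynthetic reasoning

**Ring A, cut last.** In 19 the bonds C1–C2 and C5–C6 of ring A are cut. This leads back, through the cyclohexadiene 18, to the didepside but-2-ynoate 14 and the diene 17.
- The cut removes a whole ring.
- It removes the hindered A–B acylation, because the ester C–O bond already exists in 14 at an unhindered carbonyl.
- It removes the protecting group that O2 of ring A would otherwise need.
- The forward reaction must give one orientation only. It must also aromatise so that O2 ends as hydroxyl and O4 keeps its methyl group.

**Acyl–oxygen bond of the butynoate in 14.** This cut gives the didepside phenol 13 and but-2-ynoic acid 10. The carbonyl carries only a linear alkyne, and O4 of ring B is flanked by two hydrogens. The forward step is therefore an ordinary esterification of an unhindered acid with an unhindered phenol.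

**Ring B.** In 13 the bonds C1–C2 and C5–C6 of ring B are cut in the same way, leading through 12 to the aryl but-2-ynoate 11 and the diene 6. Diene 6 is the constitutional counterpart of 17. It bears two methoxy groups at C1 and the silyloxy group at C3, so the new ring keeps a methyl group on O2 and releases O4 as the free phenol needed for the next acylation. The opposite oxygen pattern is obtained by exchanging the diene and needs no protecting group.

**Ring C.** Compound 11 is cut at its butynoate ester to 9 and 10. In 9 the bonds C1–C2 and C5–C6 are cut to give, through 8, methyl but-2-ynoate 7 and again 6. This first cycloaddition also tests the reaction type on the simplest substrate.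

**The dienes.**
- Diene 6 is the silyl dienol ether of 5, whose methyl group is its only enolisable position.
- Compound 5 comes from 4 by exchange of both vinylic chlorides for methoxy groups.
- Compound 4 comes, through 3, from 1 and 2 by acylation of the alkene.
- Diene 17 comes from 15 through the dienolate 16.
- All carbon atoms of 19 thus derive from five small open-chain compounds: 1, 2, 7, 10 and 15.

## Alternatives that were turned down

**Alternative 1:** The textbook route cuts both depside C(=O)–O bonds and joins three ready-made arene units.
- *Forward plan.* Methyl 2,4-dihydroxy-6-methylbenzoate A1 is benzylated on O4 and methylated on O2. It is then either hydrogenolysed to 9 or saponified to 4-(benzyloxy)-2-methoxy-6-methylbenzoic acid A2.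
- A second portion of A1 is methylated on O4, benzylated on O2 and saponified to 2-(benzyloxy)-4-methoxy-6-methylbenzoic acid A3.
- *Key step.* Phenol 13 (itself made from A2 and 9) is acylated with activated A3 to give the O-benzyl tridepside A4, which is then hydrogenolysed.
- *Why turned down.* Both acylations take place at carbonyl groups with two ortho substituents, and two equally hindered methyl esters must be saponified under forcing conditions. Two benzyl groups are put on and taken off. About eleven operations result, none of which builds skeleton.

**Alternative 2:** The biomimetic route cuts the depside C–O bond together with the C1–C6 bond of ring A.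
- *Forward plan.* Thermolysis of 2,2-dimethyl-6-(2,4-dioxopentyl)-4H-1,3-dioxin-4-one A5 releases the acylketene 3,5,7-trioxooct-1-en-1-one A6. Phenol 13 traps it as the aryl 3,5,7-trioxooctanoate A7.
- An aldol condensation and aromatisation gives the 4-O-demethyl tridepside A8, which is methylated on the free O4.
- *Why turned down.* Every ring is born with both O2 and O4 as hydroxyl. This suits ring A at the price of one more step. In rings B and C, however, the chelated and less reactive O2 would have to be methylated while O4 stays free, which brings the protecting groups back.
- A7 is an aryl ester of a 1,3-dicarbonyl acid. It can lose its phenoxide by an E1cB path under the basic aromatisation conditions.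
- A5 itself needs about three steps.

**Alternative 3:** The central ring B is closed last, with both flanks in place.
- *Forward plan.* The bonds C1–C2 and C5–C6 of ring B are formed from the dienophile 11 and the dienyl ester 4,4-dimethoxybuta-1,3-dien-2-yl 2-(benzyloxy)-4-methoxy-6-methylbenzoate A9. This gives A4, which is then hydrogenolysed.
- *What it offers.* This is the most convergent form of the chosen bond set.
- *Why turned down.* The acyloxy group at C3 of A9 is a much weaker donor than a silyloxy group, so it lowers the reactivity of the diene towards an already sluggish β-methyl ynoate.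
- A9 would have to come from O-acylation of the enolate of 5 with an activated form of the hindered acid A3, in competition with C-acylation.
- A9 is at once a ketene acetal and an acyl donor, so self-acylation is a risk.
- Ring A would again have to be made separately and protected.

Key step: step 9

Assumption: the ketene acetal geometry of 16 and 17 and the configuration of the ketal carbon of 18 are erased on aromatisation, so they are left undefined in the SMILES strings.

## Route

Step 1
Reactants: 1 acetyl chloride; 2 1,1-dichloroethene
Product: 4 4,4-dichlorobut-3-en-2-one, via 4,4,4-trichlorobutan-2-one 3 (not isolated)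
Conditions: AlCl3 (1.1 equiv), CH2Cl2, 0 °C to rt; ice, aq HCl; distillation under reduced pressure (loss of HCl)
Reagents that add atoms: none
Why: Aliphatic Friedel–Crafts (Kondakov-type) acylation; the acylium ion adds to the CH2 terminus of 2 because the cation is then stabilised by two chlorine atoms, and chloride capture gives 3. On heating, 3 loses HCl to give the conjugated enone 4.

Step 2
Reactants: 4 4,4-dichlorobut-3-en-2-one
Product: 5 4,4-dimethoxybut-3-en-2-one
Conditions: NaOMe (2.2 equiv), MeOH, 0 °C to rt; filtration, distillation
Reagents that add atoms: sodium methoxide, [Na+].[O-]C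
Why: Two conjugate addition–elimination events (vinylogous acyl substitution) replace both vinylic chlorides. The push–pull product 5 is far less electrophilic than 4, which stops the sequence at the acylketene acetal.

Step 3
Reactants: 5 4,4-dimethoxybut-3-en-2-one
Product: 6 1,1-dimethoxy-3-(trimethylsilyloxy)buta-1,3-diene
Conditions: Me3SiCl (1.5 equiv), Et3N (2 equiv), ZnCl2 (0.05 equiv), toluene, 40 °C; filtration under N2, distillation
Reagents that add atoms: chlorotrimethylsilane, C[Si](C)(C)Cl
Why: Soft enolisation and O-silylation of a methyl ketone; the CH3 group is the only enolisable position, so a single cross-conjugated silyloxydiene can form. A non-aqueous work-up protects the ketene acetal.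

Step 4
Reactants: 6 1,1-dimethoxy-3-(trimethylsilyloxy)buta-1,3-diene; 7 methyl but-2-ynoate
Product: 9 methyl 4-hydroxy-2-methoxy-6-methylbenzoate, via cycloadduct 8 (not isolated)
Conditions: 6 (2 equiv), neat, base-washed sealed tube, 120 °C; then 0.5 M aq HCl, THF, rt
Reagents that add atoms: none
Why: Diels–Alder reaction of a 1,1,3-trioxygenated diene with an alk-2-ynoate, followed by aromatisation; the unsubstituted C4 of 6 bonds to the β-carbon of 7 and the ketene acetal carbon to the α-carbon. Adduct 8 loses one of its two geminal methoxy groups and its silyl group, so O2 stays methylated and O4 appears as the free phenol.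

Step 5
Reactants: 9 methyl 4-hydroxy-2-methoxy-6-methylbenzoate; 10 but-2-ynoic acid
Product: 11 methyl 4-(but-2-ynoyloxy)-2-methoxy-6-methylbenzoate
Conditions: 10 (1.2 equiv), DCC (1.2 equiv), DMAP (0.1 equiv), CH2Cl2, 0 °C to rt
Reagents that add atoms: none
Why: Steglich esterification, the usual way to aryl alk-2-ynoates; the acid carbonyl carries only a linear alkyne and the phenol is flanked by two hydrogens. Low temperature and little DMAP suppress conjugate addition to the ynoate.

Step 6
Reactants: 11 methyl 4-(but-2-ynoyloxy)-2-methoxy-6-methylbenzoate; 6 1,1-dimethoxy-3-(trimethylsilyloxy)buta-1,3-diene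
Product: 13 methyl 4-[(4-hydroxy-2-methoxy-6-methylbenzoyl)oxy]-2-methoxy-6-methylbenzoate, via cycloadduct 12 (not isolated)
Conditions: 6 (3 equiv, in portions), toluene, sealed tube, 120 °C; then 0.5 M aq HCl, THF, rt
Reagents that add atoms: none
Why: Same Diels–Alder reaction and aromatisation as in step 4, with the same orientation; the aryl ester lowers the LUMO of the ynoate further and 11 has no acidic hydrogen and no other dienophilic π bond. Ring B is built on the finished ester, so the hindered B–C depside bond needs no acylation, and O4 of ring B is set free for the next cycle.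

Step 7
Reactants: 13 methyl 4-[(4-hydroxy-2-methoxy-6-methylbenzoyl)oxy]-2-methoxy-6-methylbenzoate; 10 but-2-ynoic acid
Product: 14 methyl 4-{[4-(but-2-ynoyloxy)-2-methoxy-6-methylbenzoyl]oxy}-2-methoxy-6-methylbenzoate
Conditions: 10 (1.2 equiv), DCC (1.2 equiv), DMAP (0.1 equiv), CH2Cl2, 0 °C to rt
Reagents that add atoms: none
Why: Steglich esterification as in step 5; 13 has a single free hydroxyl group. Its di-ortho-substituted depside and methyl ester carbonyls are too hindered to be attacked by DMAP under these conditions.

Step 8
Reactants: 15 methyl (E)-3-methoxybut-2-enoate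
Product: 17 1,3-dimethoxy-1-(trimethylsilyloxy)buta-1,3-diene, via lithium dienolate 16 (not isolated)
Conditions: LiN(i-Pr)2 (1.1 equiv, commercial solution), THF, −78 °C; Me3SiCl (1.2 equiv), −78 °C to rt; pentane, filtration, distillation
Reagents that add atoms: chlorotrimethylsilane, C[Si](C)(C)Cl
Why: γ-Deprotonation of a β-alkoxy enoate gives the extended dienolate 16, which the hard silyl electrophile captures on oxygen. This is the standard preparation of the Brassard diene.

Step 9
Reactants: 14 methyl 4-{[4-(but-2-ynoyloxy)-2-methoxy-6-methylbenzoyl]oxy}-2-methoxy-6-methylbenzoate; 17 1,3-dimethoxy-1-(trimethylsilyloxy)buta-1,3-diene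
Product: 19 methyl 4-({4-[(2-hydroxy-4-methoxy-6-methylbenzoyl)oxy]-2-methoxy-6-methylbenzoyl}oxy)-2-methoxy-6-methylbenzoate, via cycloadduct 18 (not isolated)
Conditions: 17 (3 equiv, in portions), toluene, base-washed sealed tube, 115 °C; then 0.5 M aq HCl, THF, rt
Reagents that add atoms: none
Why: This is a normal-electron-demand Diels–Alder reaction followed by aromatisation, the reaction type long used to make resorcylate esters from 1-alkoxy-1-silyloxy-3-alkoxybutadienes and alk-2-ynoate esters. The HOMO of 17 is largest at the unsubstituted C4 terminus, towards which all three oxygen donors push, and the LUMO of 14 is largest at the methyl-bearing β-carbon, so C4 bonds to the β-carbon (ring A C5–C6) and the ketene acetal carbon to the α-carbon (ring A C1–C2) in a concerted but strongly asynchronous intermolecular (4+2) closure of the six-membered ring. This one orientation places the carboxyl carbon at C1, oxygen at C2 and C4 and the methyl group at C6, which is the whole substitution pattern of ring A. The ester oxygen of 14 belongs to a phenol that is conjugated to a para carbonyl group, so this ynoate should be a better acceptor than the alkyl alk-2-ynoates of the known cases. Adduct 18 is a cyclohexa-1,4-diene with a mixed methyl silyl ketal at the future C2: acid cleaves the weak O–Si bond, the hemiketal expels its methoxy group and the dienone enolises through the C5 methylene group, so O2 ends as the free hydroxyl chelated to the new depside carbonyl while O4 keeps its methyl group. The ketal carbon of 18 is the only stereocentre formed and it is erased. Chemoselectivity rests on the absence of any other dienophilic π bond or acidic hydrogen in 14 and on the inertness of its three hindered or aromatic esters towards a neutral silyl ketene acetal. The step also turns an unhindered ester into the di-ortho-substituted A–B depside ester, so no acyl transfer ever has to occur at a hindered carbonyl and no protecting group is used.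

## Compound list

1 | acetyl chloride | CC(=O)Cl | starting material
2 | 1,1-dichloroethene | C=C(Cl)Cl | starting material
3 | 4,4,4-trichlorobutan-2-one | CC(=O)CC(Cl)(Cl)Cl | intermediate
4 | 4,4-dichlorobut-3-en-2-one | CC(=O)C=C(Cl)Cl | intermediate
5 | 4,4-dimethoxybut-3-en-2-one | CC(=O)C=C(OC)OC | intermediate
6 | 1,1-dimethoxy-3-(trimethylsilyloxy)buta-1,3-diene | C=C(O[Si](C)(C)C)C=C(OC)OC | intermediate
7 | methyl but-2-ynoate | CC#CC(=O)OC | starting material
8 | methyl 6,6-dimethoxy-2-methyl-4-(trimethylsilyloxy)cyclohexa-1,4-diene-1-carboxylate | COC(=O)C1=C(C)CC(O[Si](C)(C)C)=CC1(OC)OC | intermediate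
9 | methyl 4-hydroxy-2-methoxy-6-methylbenzoate | COC(=O)c1c(C)cc(O)cc1OC | intermediate
10 | but-2-ynoic acid | CC#CC(=O)O | starting material
11 | methyl 4-(but-2-ynoyloxy)-2-methoxy-6-methylbenzoate | COC(=O)c1c(C)cc(OC(=O)C#CC)cc1OC | intermediate
12 | 3-methoxy-4-(methoxycarbonyl)-5-methylphenyl 6,6-dimethoxy-2-methyl-4-(trimethylsilyloxy)cyclohexa-1,4-diene-1-carboxylate | COC(=O)c1c(C)cc(OC(=O)C2=C(C)CC(O[Si](C)(C)C)=CC2(OC)OC)cc1OC | intermediate
13 | methyl 4-[(4-hydroxy-2-methoxy-6-methylbenzoyl)oxy]-2-methoxy-6-methylbenzoate | COC(=O)c1c(C)cc(OC(=O)c2c(C)cc(O)cc2OC)cc1OC | intermediate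
14 | methyl 4-{[4-(but-2-ynoyloxy)-2-methoxy-6-methylbenzoyl]oxy}-2-methoxy-6-methylbenzoate | COC(=O)c1c(C)cc(OC(=O)c2c(C)cc(OC(=O)C#CC)cc2OC)cc1OC | intermediate
15 | methyl (E)-3-methoxybut-2-enoate | CO/C(C)=C/C(=O)OC | starting material
16 | lithium 1,3-dimethoxybuta-1,3-dien-1-olate | [Li+].C=C(OC)C=C([O-])OC | intermediate
17 | 1,3-dimethoxy-1-(trimethylsilyloxy)buta-1,3-diene | C=C(OC)C=C(OC)O[Si](C)(C)C | intermediate
18 | ester of phenol 13 (through O4 of ring B) with 4,6-dimethoxy-2-methyl-6-(trimethylsilyloxy)cyclohexa-1,4-diene-1-carboxylic acid, racemic at the ketal carbon | COC(=O)c1c(C)cc(OC(=O)c2c(C)cc(OC(=O)C3=C(C)CC(OC)=CC3(OC)O[Si](C)(C)C)cc2OC)cc1OC | intermediate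
19 | methyl 4-({4-[(2-hydroxy-4-methoxy-6-methylbenzoyl)oxy]-2-methoxy-6-methylbenzoyl}oxy)-2-methoxy-6-methylbenzoate (CNP0362907.0) | COC(=O)c1c(C)cc(OC(=O)c2c(C)cc(OC(=O)c3c(C)cc(OC)cc3O)cc2OC)cc1OC | target

## Step count and risk

Total step count: 9. The longest linear sequence is 8 steps (steps 1 to 7 and step 9); step 8 is a one-step side branch.

**Step 9 (key step).**
- *What may go wrong.* The β-methyl group makes the ynoate a slow dienophile. Thermal silyl migration, adventitious protonation or oligomerisation of 17 may therefore outrun the cycloaddition.
- A second risk is the wrong partition in the collapse of the mixed ketal of 18. Loss of the silyloxy group in place of the methoxy group would leave O2 of ring A methylated.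
- *Fallback.* It sets out from 13 and comes back at 19; steps 7 and 8 fall away. Compound 13 is condensed with purchased 2-hydroxy-4-methoxy-6-methylbenzoic acid F1 by (CF3CO)2O in toluene at rt.
- The electron-rich, di-ortho-substituted acid ionises readily to an acylium-type donor, for which the ortho groups are no obstacle. The chelated hydroxyl of F1 is a much poorer nucleophile than the free O4–H of 13, so no protection is needed.

**Step 6.**
- *What may go wrong.* If 12 aromatises already at 120 °C, the alcohol that is released can cleave the activated aryl butynoate of unreacted 11 by transesterification. The excess of 6, which consumes protic material, is meant to prevent this, but the diene may also be lost thermally before conversion is complete.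
- *Fallback.* It sets out from 9 and comes back at 13, using classical depside chemistry.
- One part of 9 is benzylated (BnBr, K2CO3, acetone) to methyl 4-(benzyloxy)-2-methoxy-6-methylbenzoate F2.
- F2 is saponified (KOH, aq DMSO, 100 °C) to 4-(benzyloxy)-2-methoxy-6-methylbenzoic acid F3.
- F3 is condensed with a second part of 9 ((CF3CO)2O, toluene, rt) to methyl 4-{[4-(benzyloxy)-2-methoxy-6-methylbenzoyl]oxy}-2-methoxy-6-methylbenzoate F4.
- F4 is hydrogenolysed (H2, Pd/C, EtOAc) to 13.

**Step 4.**
- *What may go wrong.* Methyl but-2-ynoate is the least activated of the three dienophiles and is volatile, so conversion may be slow and incomplete while the diene decomposes.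
- *Fallback.* It sets out from 6 and comes back at 9. The alkyne is replaced by a cumulated diene, purchased methyl buta-2,3-dienoate F5. Its α,β-double bond ends in an sp carbon without a blocking substituent and reacts at about 70 °C with the same orientation.
- The product is methyl 2,2-dimethoxy-6-methylidene-4-(trimethylsilyloxy)cyclohex-3-ene-1-carboxylate F6. Dilute acid converts F6 into 9 by loss of one methoxy group, desilylation and migration of the exocyclic double bond into the ring.

**Step 1.**
- *What may go wrong.* Cationic polymerisation of 2 and incomplete loss of HCl from 3 can make the isolation of 4 inefficient, and 4 is a lachrymatory, base-sensitive enone.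
- *Fallback.* It sets out from 1 and comes back at 5, bypassing steps 1 and 2. Compound 1 is added to two equivalents of purchased 1,1-dimethoxyethene F7 in ether at 0 °C.
- This is C-acylation of a ketene acetal. The first equivalent is acylated, and the second takes up the hydrogen chloride and is consumed.

## Further compounds

F1 | step 9 | 2-hydroxy-4-methoxy-6-methylbenzoic acid (purchased) | COc1cc(C)c(C(=O)O)c(O)c1
F2 | step 6 | methyl 4-(benzyloxy)-2-methoxy-6-methylbenzoate | COC(=O)c1c(C)cc(OCc2ccccc2)cc1OC
F3 | step 6 | 4-(benzyloxy)-2-methoxy-6-methylbenzoic acid | OC(=O)c1c(C)cc(OCc2ccccc2)cc1OC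
F4 | step 6 | methyl 4-{[4-(benzyloxy)-2-methoxy-6-methylbenzoyl]oxy}-2-methoxy-6-methylbenzoate | COC(=O)c1c(C)cc(OC(=O)c2c(C)cc(OCc3ccccc3)cc2OC)cc1OC
F5 | step 4 | methyl buta-2,3-dienoate (purchased) | C=C=CC(=O)OC
F6 | step 4 | methyl 2,2-dimethoxy-6-methylidene-4-(trimethylsilyloxy)cyclohex-3-ene-1-carboxylate (racemic) | COC(=O)C1C(=C)CC(O[Si](C)(C)C)=CC1(OC)OC
F7 | step 1 | 1,1-dimethoxyethene (purchased) | C=C(OC)OC
A1 | alternative 1 | methyl 2,4-dihydroxy-6-methylbenzoate | COC(=O)c1c(C)cc(O)cc1O
A2 | alternative 1 | 4-(benzyloxy)-2-methoxy-6-methylbenzoic acid | OC(=O)c1c(C)cc(OCc2ccccc2)cc1OC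
A3 | alternative 1 | 2-(benzyloxy)-4-methoxy-6-methylbenzoic acid | COc1cc(C)c(C(=O)O)c(OCc2ccccc2)c1
A4 | alternative 1 | methyl 4-({4-[(2-(benzyloxy)-4-methoxy-6-methylbenzoyl)oxy]-2-methoxy-6-methylbenzoyl}oxy)-2-methoxy-6-methylbenzoate | COC(=O)c1c(C)cc(OC(=O)c2c(C)cc(OC(=O)c3c(C)cc(OC)cc3OCc4ccccc4)cc2OC)cc1OC
A5 | alternative 2 | 2,2-dimethyl-6-(2,4-dioxopentyl)-4H-1,3-dioxin-4-one | CC(=O)CC(=O)CC1=CC(=O)OC(C)(C)O1
A6 | alternative 2 | 3,5,7-trioxooct-1-en-1-one | CC(=O)CC(=O)CC(=O)C=C=O
A7 | alternative 2 | 3,5,7-trioxooctanoate of phenol 13 | CC(=O)CC(=O)CC(=O)CC(=O)Oc1cc(C)c(C(=O)Oc2cc(C)c(C(=O)OC)c(OC)c2)c(OC)c1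
A8 | alternative 2 | methyl 4-({4-[(2,4-dihydroxy-6-methylbenzoyl)oxy]-2-methoxy-6-methylbenzoyl}oxy)-2-methoxy-6-methylbenzoate | COC(=O)c1c(C)cc(OC(=O)c2c(C)cc(OC(=O)c3c(C)cc(O)cc3O)cc2OC)cc1OC
A9 | alternative 3 | 4,4-dimethoxybuta-1,3-dien-2-yl 2-(benzyloxy)-4-methoxy-6-methylbenzoate | C=C(OC(=O)c1c(C)cc(OC)cc1OCc2ccccc2)C=C(OC)OC
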